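**Plan**
- Retrosynthesis: remove the C1–C10 epoxide oxygen, the C8 acyl group (invertive esterification of an 8α-alcohol) and C13 (Mannich methylenation); cut O6–C12 and C7–C11 (lactone from the C6–C7 enolate and bromoacetate); cut C8–C9 by a retro-oxy-Cope step, which remakes the C1–C6 bond of a cyclohexenol; then cut C6–C7 (alkoxyacetylide addition) and C1–C10 (conjugate addition to a quinone monoketal).
- Enabling feature: C10=C1 (the epoxide precursor) and the oxygenated C6–C7 unit flank C8–C9 as a 1,5-diene, C1=C10–C9–C8–C7=C6–O(−). The cis C4=C5 bond lets C1–C6 be a cyclohexene, so the ten-membered carbocycle is the four-atom ring-enlarged form of a six-membered ring C1–C6.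
- Forward order: arene → six-membered ring C1–C6 (steps 1–7) → 1,5-diene (steps 8–10) → ten-membered ring carrying the C7 side chain (step 11) → γ-lactone → α-methylene → C8 ester → epoxide → desilylation.
- Stereochemistry: C1 (sacrificial) from the [Rh(cod)2]BF4/(S)-BINAP catalyst; C3 by Luche reduction cis to it; the sacrificial C6 carbinol by addition anti to the isopropenyl group; C8 by chirality transfer through the chair (8α, inverted to 8β in the esterification); C7 by alkylation on the outer enolate face; C6 by chelation-controlled reduction; the epoxide by peripheral attack on the E C1=C10 bond.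

Key step: step 11

Remark 1: ten-membered-ring compounds carry germacrane numbering (ring C1–C10, C11–C13 on C7, C14 on C10, C15 on C4), and α/β refer to the usual drawing with H-7 α. In the cyclohexenone 12, ring atoms C1, C2, C3, C4, C5, C6 become germacrane C6, C5, C4, C3, C2, C1. TBS = tert-butyldimethylsilyl, PMB = 4-methoxybenzyl.
Remark 2: the sense of induction of (S)-BINAP in step 4 is assumed to parallel that known for simple cyclohex-2-enones; if it is the opposite, (R)-BINAP is used.

**Step 1**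
Reactants: 1 2-hydroxy-5-methoxybenzaldehyde
Product: 2 2-(hydroxymethyl)-4-methoxyphenol
Conditions: NaBH4, MeOH, 0 °C
Reagents that add atoms: none
Why: Borohydride reduction of the aryl aldehyde should give the benzylic alcohol that becomes C15–OH; no stereocentre is formed.

**Step 2**
Reactants: 2 2-(hydroxymethyl)-4-methoxyphenol; 3 tert-butyldimethylsilyl chloride
Product: 4 2-{[(tert-butyldimethylsilyl)oxy]methyl}-4-methoxyphenol
Conditions: imidazole, CH2Cl2, 0 °C
Reagents that add atoms: tert-butyldimethylsilyl chloride (3), CC(C)(C)[Si](C)(C)Cl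
Why: Silyl ether formation should occur at the primary benzylic hydroxyl in preference to the hydrogen-bonded, less nucleophilic phenol, which must stay free for step 3.

**Step 3**
Reactants: 4 2-{[(tert-butyldimethylsilyl)oxy]methyl}-4-methoxyphenol; 5 methanol
Product: 6 2-{[(tert-butyldimethylsilyl)oxy]methyl}-4,4-dimethoxycyclohexa-2,5-dien-1-one
Conditions: PhI(OAc)2, MeOH, 0 °C
Reagents that add atoms: methanol (5), CO
Why: Oxidative dearomatisation of a para-methoxyphenol in methanol should give the para-quinone monoketal, whose ketone is the future C3 and whose ketal is the future C6.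

**Step 4**
Reactants: 6 2-{[(tert-butyldimethylsilyl)oxy]methyl}-4,4-dimethoxycyclohexa-2,5-dien-1-one; 7 potassium trifluoro(prop-1-en-2-yl)borate
Product: 8 (S)-2-{[(tert-butyldimethylsilyl)oxy]methyl}-4,4-dimethoxy-5-(prop-1-en-2-yl)cyclohex-2-en-1-one
Conditions: [Rh(cod)2]BF4 (cat.), (S)-BINAP (cat.), Et3N, PhMe/H2O, rt
Reagents that add atoms: potassium trifluoro(prop-1-en-2-yl)borate (7), [K+].C=C(C)[B-](F)(F)F
Why: Rhodium-catalysed asymmetric conjugate addition (Hayashi–Miyaura type) of the alkenyl trifluoroborate should occur only at the unsubstituted enone (the α-substituted one is inert), and the (S)-BINAP ligand sets the isopropenyl-bearing centre (S; future C1, which carries C10, C9 and C14).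

**Step 5**
Reactants: 8 (S)-2-{[(tert-butyldimethylsilyl)oxy]methyl}-4,4-dimethoxy-5-(prop-1-en-2-yl)cyclohex-2-en-1-one
Product: 9 (1S,5S)-2-{[(tert-butyldimethylsilyl)oxy]methyl}-4,4-dimethoxy-5-(prop-1-en-2-yl)cyclohex-2-en-1-ol
Conditions: NaBH4, CeCl3·7H2O, MeOH, −78 °C
Reagents that add atoms: none
Why: Luche 1,2-reduction should deliver hydride to the ring face anti to the isopropenyl group, as in the reduction of carvone to cis-carveol, giving the cis alcohol and so the future C3 centre (S).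

**Step 6**
Reactants: 9 (1S,5S)-2-{[(tert-butyldimethylsilyl)oxy]methyl}-4,4-dimethoxy-5-(prop-1-en-2-yl)cyclohex-2-en-1-ol; 3 tert-butyldimethylsilyl chloride
Product: 10 tert-butyl{[(1S,5S)-2-{[(tert-butyldimethylsilyl)oxy]methyl}-4,4-dimethoxy-5-(prop-1-en-2-yl)cyclohex-2-en-1-yl]oxy}dimethylsilane
Conditions: imidazole, DMF, rt
Reagents that add atoms: tert-butyldimethylsilyl chloride (3), CC(C)(C)[Si](C)(C)Cl
Why: Silyl ether formation under basic conditions protects the C3 hydroxyl without touching the acid-labile dimethyl ketal.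

**Step 7**
Reactants: 10 tert-butyl{[(1S,5S)-2-{[(tert-butyldimethylsilyl)oxy]methyl}-4,4-dimethoxy-5-(prop-1-en-2-yl)cyclohex-2-en-1-yl]oxy}dimethylsilane; 11 water
Product: 12 (4S,6S)-4-[(tert-butyldimethylsilyl)oxy]-3-{[(tert-butyldimethylsilyl)oxy]methyl}-6-(prop-1-en-2-yl)cyclohex-2-en-1-one
Conditions: pyridinium p-toluenesulfonate (cat.), acetone/H2O, rt
Reagents that add atoms: water (11), O
Why: Mild acid hydrolysis of the allylic dimethyl ketal should unmask the enone (future C6 ketone) while the silyl ethers and the α-stereocentre survive the weakly acidic medium.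

**Step 8**
Reactants: 13 4-methoxybenzyl alcohol; 14 trichloroethylene
Product: 15 1-({[(E)-1,2-dichloroethenyl]oxy}methyl)-4-methoxybenzene
Conditions: KH, THF, 0 °C → rt
Reagents that add atoms: trichloroethylene (14), ClC=C(Cl)Cl
Why: The potassium alkoxide should add to dichloroacetylene generated in situ from trichloroethylene (elimination–addition) to give the 1,2-dichlorovinyl ether, a stable precursor of the alkoxyacetylide.

**Step 9**
Reactants: 12 (4S,6S)-4-[(tert-butyldimethylsilyl)oxy]-3-{[(tert-butyldimethylsilyl)oxy]methyl}-6-(prop-1-en-2-yl)cyclohex-2-en-1-one; 15 1-({[(E)-1,2-dichloroethenyl]oxy}methyl)-4-methoxybenzene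
Product: 17 (1S,4S,6S)-4-[(tert-butyldimethylsilyl)oxy]-3-{[(tert-butyldimethylsilyl)oxy]methyl}-1-{[(4-methoxybenzyl)oxy]ethynyl}-6-(prop-1-en-2-yl)cyclohex-2-en-1-ol, via lithium alkoxyacetylide 16 (not isolated)
Conditions: n-BuLi (2.1 equiv to 15), THF, −78 → −40 °C; then 12, −78 °C; NH4Cl (aq)
Reagents that add atoms: 1-({[(E)-1,2-dichloroethenyl]oxy}methyl)-4-methoxybenzene (15), COc1ccc(CO/C(Cl)=C\Cl)cc1
Why: Dehydrochlorination and chlorine–lithium exchange give the lithium alkoxyacetylide, which should add 1,2 to the enone on the face anti to the adjacent isopropenyl group (and to the silyloxy group on the same face), setting the sacrificial C6 carbinol centre (S) with the hydroxyl cis to the isopropenyl group (acetylide addition to a ketone).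

**Step 10**
Reactants: 17 (1S,4S,6S)-4-[(tert-butyldimethylsilyl)oxy]-3-{[(tert-butyldimethylsilyl)oxy]methyl}-1-{[(4-methoxybenzyl)oxy]ethynyl}-6-(prop-1-en-2-yl)cyclohex-2-en-1-ol
Product: 18 (1S,4S,6S)-4-[(tert-butyldimethylsilyl)oxy]-3-{[(tert-butyldimethylsilyl)oxy]methyl}-1-{(E)-2-[(4-methoxybenzyl)oxy]ethenyl}-6-(prop-1-en-2-yl)cyclohex-2-en-1-ol
Conditions: LiAlH4, THF, 0 °C → rt; KNaC4H4O6 (aq), no acid
Reagents that add atoms: none
Why: Hydroxyl-directed trans-hydroalumination of the propargylic alcohol followed by protonolysis should give the E enol ether (C7=C8), the geometry that places the C8 oxygen equatorial in the chair of step 11.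

**Step 11**
Reactants: 18 (1S,4S,6S)-4-[(tert-butyldimethylsilyl)oxy]-3-{[(tert-butyldimethylsilyl)oxy]methyl}-1-{(E)-2-[(4-methoxybenzyl)oxy]ethenyl}-6-(prop-1-en-2-yl)cyclohex-2-en-1-ol; 19 methyl bromoacetate
Product: 22 methyl (1(10)E,4Z)-3β,15-bis(TBS-oxy)-8α-(PMB-oxy)-6-oxo-13-norgermacra-1(10),4-dien-12-oate (3S,7R,8S; side chain 7β), via potassium alkoxide 20 (not isolated), via potassium dienolate 21 (not isolated)
Conditions: KN(SiMe3)2 (1.05 equiv), 18-crown-6, THF, −78 °C → rt; then −78 °C, BrCH2CO2Me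
Reagents that add atoms: methyl bromoacetate (19), COC(=O)CBr
Why: Deprotonation gives alkoxide 20, whose 1,5-diene C9=C10–C1–C6(O−)–C7=C8 undergoes the alkoxide-accelerated [3,3] sigmatropic shift (anionic oxy-Cope rearrangement), breaking the ring bond C1–C6 while C8–C9 forms, and the released dienolate 21 is C-alkylated at C7 by methyl bromoacetate. The closest known reaction type is the anionic oxy-Cope ring expansion of trans-1,2-dialkenylcyclohex-2-enols to (Z,E)-cyclodeca-2,6-dienones with in situ trapping of the enolate. The ten-membered ring is closed not by an end-to-end cyclisation but by a four-atom ring enlargement (six to ten) through a six-centre chair transition state in which both ring bonds (C1–C2 and C6–C5) and the benzyloxy group of the E enol ether are equatorial. C8 is set by chirality transfer from C1 and C6 through this chair (8α oxygen, to be inverted in step 15), the equatorial C2 gives the E C1=C10 bond and the Z C4=C5 bond is inherited from the cyclohexene, while C7 is set in the alkylation, which should occur on the outer face of the enolate, anti to the C8–C9 ring bond that spans the inner face. The step needs chair over boat (secured by the trans-diequatorial alkenyl groups) and C-alkylation over β-elimination of the C8 alkoxide (the C8–O bond lies near the enolate plane in the conformer delivered by the chair and overlaps poorly with the enolate π system, and the mixture is recooled and the enolate trapped at −78 °C once the rearrangement is complete).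

**Step 12**
Reactants: 22 methyl (1(10)E,4Z)-3β,15-bis(TBS-oxy)-8α-(PMB-oxy)-6-oxo-13-norgermacra-1(10),4-dien-12-oate
Product: 24 (1(10)E,4Z)-3β,15-bis(TBS-oxy)-8α-(PMB-oxy)-13-norgermacra-1(10),4-dien-12,6α-olide, via hydroxy ester 23 (not isolated)
Conditions: Zn(BH4)2, Et2O, −20 °C; then pyridinium p-toluenesulfonate (cat.), PhMe, 40 °C
Reagents that add atoms: none
Why: Chelation-controlled 1,2-reduction (zinc bridging the C6 carbonyl and the 8α-benzyloxy oxygen) should deliver hydride anti to both the C7 side chain and C9, giving the 6α-alcohol (6R; 6,8-syn and 6,7-trans), which closes the trans-fused γ-lactone by acid-catalysed lactonisation.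

**Step 13**
Reactants: 24 (1(10)E,4Z)-3β,15-bis(TBS-oxy)-8α-(PMB-oxy)-13-norgermacra-1(10),4-dien-12,6α-olide; 25 N,N-dimethylmethyleneiminium iodide (Eschenmoser's salt)
Product: 29 (1(10)E,4Z)-3β,15-bis(TBS-oxy)-8α-(PMB-oxy)germacra-1(10),4,11(13)-trien-12,6α-olide, via lithium enolate 26 (not isolated), via Mannich base 27 (not isolated), via ammonium iodide 28 (not isolated)
Conditions: LiN(i-Pr)2, THF, −78 °C; CH2=NMe2+ I−, −78 → 0 °C; then MeI, MeOH, rt; then NaHCO3 (aq), CH2Cl2
Reagents that add atoms: N,N-dimethylmethyleneiminium iodide (25), C=[N+](C)C.[I-]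
Why: Mannich aminomethylation of the lactone enolate followed by quaternisation and Hofmann-type elimination is the standard α-methylenation of γ-lactones; C11 becomes trigonal, so no stereocentre remains there.

**Step 14**
Reactants: 29 (1(10)E,4Z)-3β,15-bis(TBS-oxy)-8α-(PMB-oxy)germacra-1(10),4,11(13)-trien-12,6α-olide
Product: 30 (1(10)E,4Z)-3β,15-bis(TBS-oxy)-8α-hydroxygermacra-1(10),4,11(13)-trien-12,6α-olide
Conditions: DDQ, CH2Cl2/pH 7 buffer (Na2HPO4/NaH2PO4), 0 °C → rt
Reagents that add atoms: none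
Why: Oxidative cleavage of the 4-methoxybenzyl ether by DDQ should free the 8α-hydroxyl without affecting silyl ethers, alkenes or the methylene lactone.

**Step 15**
Reactants: 30 (1(10)E,4Z)-3β,15-bis(TBS-oxy)-8α-hydroxygermacra-1(10),4,11(13)-trien-12,6α-olide; 31 isobutyric acid
Product: 32 (1(10)E,4Z)-3β,15-bis(TBS-oxy)-8β-(isobutyryloxy)germacra-1(10),4,11(13)-trien-12,6α-olide
Conditions: PPh3, diisopropyl azodicarboxylate (betaine preformed), PhMe, 0 °C → rt
Reagents that add atoms: isobutyric acid (31), CC(C)C(=O)O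
Why: Mitsunobu esterification should displace the activated 8α-oxygen by the carboxylate with inversion (SN2), installing the ester and correcting C8 to the required 8β (R) configuration in one operation.

**Step 16**
Reactants: 32 (1(10)E,4Z)-3β,15-bis(TBS-oxy)-8β-(isobutyryloxy)germacra-1(10),4,11(13)-trien-12,6α-olide; 33 3-chloroperoxybenzoic acid
Product: 34 1β,10α-epoxy-3β,15-bis(TBS-oxy)-8β-(isobutyryloxy)germacra-4Z,11(13)-dien-12,6α-olide
Conditions: mCPBA, NaHCO3, CH2Cl2, 0 °C
Reagents that add atoms: 3-chloroperoxybenzoic acid (33), OOC(=O)c1cccc(Cl)c1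
Why: Peracid (Prilezhaev) epoxidation should select the electron-rich E C1=C10 bond over the C4=C5 bond (deactivated by three allylic oxygens) and the conjugated C11=C13 bond, and attack on the exposed outer face of this ring-perpendicular alkene in the lactone-anchored conformer should set C1 and C10 (1R,10R; 1β,10α) in one stereospecific syn addition.

**Step 17**
Reactants: 34 1β,10α-epoxy-3β,15-bis(TBS-oxy)-8β-(isobutyryloxy)germacra-4Z,11(13)-dien-12,6α-olide
Product: 35 1β,10α-epoxy-3β,15-dihydroxy-8β-(isobutyryloxy)germacra-4Z,11(13)-dien-12,6α-olide (1R,3S,6R,7R,8R,10R)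
Conditions: Bu4NF, AcOH (1:1), THF, 0 °C → rt
Reagents that add atoms: none
Why: Buffered fluoride desilylation should remove both silyl ethers under near-neutral conditions that spare the acid-sensitive epoxide, the ester and the methylene lactone.

**Compound list**
1 | 2-hydroxy-5-methoxybenzaldehyde | COc1ccc(O)c(C=O)c1 | starting material
2 | 2-(hydroxymethyl)-4-methoxyphenol | COc1ccc(O)c(CO)c1 | intermediate
3 | tert-butyldimethylsilyl chloride | CC(C)(C)[Si](C)(C)Cl | starting material
4 | 2-{[(tert-butyldimethylsilyl)oxy]methyl}-4-methoxyphenol | COc1ccc(O)c(CO[Si](C)(C)C(C)(C)C)c1 | intermediate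
5 | methanol | CO | starting material
6 | 2-{[(tert-butyldimethylsilyl)oxy]methyl}-4,4-dimethoxycyclohexa-2,5-dien-1-one | COC1(OC)C=CC(=O)C(CO[Si](C)(C)C(C)(C)C)=C1 | intermediate
7 | potassium trifluoro(prop-1-en-2-yl)borate | [K+].C=C(C)[B-](F)(F)F | starting material
8 | (S)-2-{[(tert-butyldimethylsilyl)oxy]methyl}-4,4-dimethoxy-5-(prop-1-en-2-yl)cyclohex-2-en-1-one | O=C1C[C@@H](C(C)=C)C(OC)(OC)C=C1CO[Si](C)(C)C(C)(C)C | intermediate
9 | (1S,5S)-2-{[(tert-butyldimethylsilyl)oxy]methyl}-4,4-dimethoxy-5-(prop-1-en-2-yl)cyclohex-2-en-1-ol | O[C@H]1C[C@@H](C(C)=C)C(OC)(OC)C=C1CO[Si](C)(C)C(C)(C)C | intermediate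
10 | tert-butyl{[(1S,5S)-2-{[(tert-butyldimethylsilyl)oxy]methyl}-4,4-dimethoxy-5-(prop-1-en-2-yl)cyclohex-2-en-1-yl]oxy}dimethylsilane | CC(C)(C)[Si](C)(C)O[C@H]1C[C@@H](C(C)=C)C(OC)(OC)C=C1CO[Si](C)(C)C(C)(C)C | intermediate
11 | water | O | starting material
12 | (4S,6S)-4-[(tert-butyldimethylsilyl)oxy]-3-{[(tert-butyldimethylsilyl)oxy]methyl}-6-(prop-1-en-2-yl)cyclohex-2-en-1-one | CC(C)(C)[Si](C)(C)O[C@H]1C[C@@H](C(C)=C)C(=O)C=C1CO[Si](C)(C)C(C)(C)C | intermediate
13 | 4-methoxybenzyl alcohol | COc1ccc(CO)cc1 | starting material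
14 | trichloroethylene | ClC=C(Cl)Cl | starting material
15 | 1-({[(E)-1,2-dichloroethenyl]oxy}methyl)-4-methoxybenzene | COc1ccc(CO/C(Cl)=C\Cl)cc1 | intermediate
16 | lithium [(4-methoxybenzyl)oxy]acetylide | [Li+].[C-]#COCc1ccc(OC)cc1 | intermediate (not isolated)
17 | (1S,4S,6S)-4-[(tert-butyldimethylsilyl)oxy]-3-{[(tert-butyldimethylsilyl)oxy]methyl}-1-{[(4-methoxybenzyl)oxy]ethynyl}-6-(prop-1-en-2-yl)cyclohex-2-en-1-ol | CC(C)(C)[Si](C)(C)O[C@H]1C[C@@H](C(C)=C)[C@](O)(C#COCc2ccc(OC)cc2)C=C1CO[Si](C)(C)C(C)(C)C | intermediate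
18 | (1S,4S,6S)-4-[(tert-butyldimethylsilyl)oxy]-3-{[(tert-butyldimethylsilyl)oxy]methyl}-1-{(E)-2-[(4-methoxybenzyl)oxy]ethenyl}-6-(prop-1-en-2-yl)cyclohex-2-en-1-ol | CC(C)(C)[Si](C)(C)O[C@H]1C[C@@H](C(C)=C)[C@](O)(/C=C/OCc2ccc(OC)cc2)C=C1CO[Si](C)(C)C(C)(C)C | intermediate
19 | methyl bromoacetate | COC(=O)CBr | starting material
20 | potassium alkoxide of 18 | [K+].CC(C)(C)[Si](C)(C)O[C@H]1C[C@@H](C(C)=C)[C@]([O-])(/C=C/OCc2ccc(OC)cc2)C=C1CO[Si](C)(C)C(C)(C)C | intermediate (not isolated)
21 | potassium (1(10)E,4Z,6Z)-3β,15-bis(TBS-oxy)-8α-(PMB-oxy)cyclodecatrien-6-olate (ten-membered dienolate; germacrane ring numbering; ring bonds C5–C6 and C7–C8 trans across C6=C7) | [K+].C1/C(C)=C/C[C@H](O[Si](C)(C)C(C)(C)C)/C(CO[Si](C)(C)C(C)(C)C)=C\C(\[O-])=C\[C@H]1OCc2ccc(OC)cc2 | intermediate (not isolated)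
22 | methyl (1(10)E,4Z)-3β,15-bis(TBS-oxy)-8α-(PMB-oxy)-6-oxo-13-norgermacra-1(10),4-dien-12-oate (3S,7R,8S) | O=C1/C=C(CO[Si](C)(C)C(C)(C)C)\[C@@H](O[Si](C)(C)C(C)(C)C)C/C=C(C)/C[C@H](OCc2ccc(OC)cc2)[C@H]1CC(=O)OC | intermediate
23 | methyl (1(10)E,4Z)-3β,15-bis(TBS-oxy)-6α-hydroxy-8α-(PMB-oxy)-13-norgermacra-1(10),4-dien-12-oate | O[C@@H]1/C=C(CO[Si](C)(C)C(C)(C)C)\[C@@H](O[Si](C)(C)C(C)(C)C)C/C=C(C)/C[C@H](OCc2ccc(OC)cc2)[C@H]1CC(=O)OC | intermediate (not isolated)
24 | (1(10)E,4Z)-3β,15-bis(TBS-oxy)-8α-(PMB-oxy)-13-norgermacra-1(10),4-dien-12,6α-olide | C1C(=O)O[C@@H]2/C=C(/CO[Si](C)(C)C(C)(C)C)[C@@H](O[Si](C)(C)C(C)(C)C)C/C=C(C)/C[C@H](OCc3ccc(OC)cc3)[C@@H]12 | intermediate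
25 | N,N-dimethylmethyleneiminium iodide | C=[N+](C)C.[I-] | starting material
26 | lithium enolate of lactone 24 | [Li+].C1=C([O-])O[C@@H]2/C=C(/CO[Si](C)(C)C(C)(C)C)[C@@H](O[Si](C)(C)C(C)(C)C)C/C=C(C)/C[C@H](OCc3ccc(OC)cc3)[C@@H]12 | intermediate (not isolated)
27 | 11-(dimethylaminomethyl) derivative of lactone 24 (C11 epimers) | CN(C)CC1C(=O)O[C@@H]2/C=C(/CO[Si](C)(C)C(C)(C)C)[C@@H](O[Si](C)(C)C(C)(C)C)C/C=C(C)/C[C@H](OCc3ccc(OC)cc3)[C@@H]12 | intermediate (not isolated)
28 | trimethylammonium iodide derived from 27 | [I-].C[N+](C)(C)CC1C(=O)O[C@@H]2/C=C(/CO[Si](C)(C)C(C)(C)C)[C@@H](O[Si](C)(C)C(C)(C)C)C/C=C(C)/C[C@H](OCc3ccc(OC)cc3)[C@@H]12 | intermediate (not isolated)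
29 | (1(10)E,4Z)-3β,15-bis(TBS-oxy)-8α-(PMB-oxy)germacra-1(10),4,11(13)-trien-12,6α-olide | C=C1C(=O)O[C@@H]2/C=C(/CO[Si](C)(C)C(C)(C)C)[C@@H](O[Si](C)(C)C(C)(C)C)C/C=C(C)/C[C@H](OCc3ccc(OC)cc3)[C@@H]12 | intermediate
30 | (1(10)E,4Z)-3β,15-bis(TBS-oxy)-8α-hydroxygermacra-1(10),4,11(13)-trien-12,6α-olide | C=C1C(=O)O[C@@H]2/C=C(/CO[Si](C)(C)C(C)(C)C)[C@@H](O[Si](C)(C)C(C)(C)C)C/C=C(C)/C[C@H](O)[C@@H]12 | intermediate
31 | isobutyric acid | CC(C)C(=O)O | starting material
32 | (1(10)E,4Z)-3β,15-bis(TBS-oxy)-8β-(isobutyryloxy)germacra-1(10),4,11(13)-trien-12,6α-olide | C=C1C(=O)O[C@@H]2/C=C(/CO[Si](C)(C)C(C)(C)C)[C@@H](O[Si](C)(C)C(C)(C)C)C/C=C(C)/C[C@@H](OC(=O)C(C)C)[C@@H]12 | intermediate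
33 | 3-chloroperoxybenzoic acid | OOC(=O)c1cccc(Cl)c1 | starting material
34 | 1β,10α-epoxy-3β,15-bis(TBS-oxy)-8β-(isobutyryloxy)germacra-4Z,11(13)-dien-12,6α-olide | C=C1C(=O)O[C@@H]2/C=C(/CO[Si](C)(C)C(C)(C)C)[C@@H](O[Si](C)(C)C(C)(C)C)C[C@H]3O[C@]3(C)C[C@@H](OC(=O)C(C)C)[C@@H]12 | intermediate
35 | 1β,10α-epoxy-3β,15-dihydroxy-8β-(isobutyryloxy)germacra-4Z,11(13)-dien-12,6α-olide (1R,3S,6R,7R,8R,10R) | C=C1C(=O)O[C@@H]2/C=C(/CO)[C@@H](O)C[C@H]3O[C@]3(C)C[C@@H](OC(=O)C(C)C)[C@@H]12 | target

**Step count**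
Total: 17 steps. Longest linear sequence: 16 steps (steps 1–7 and 9–17; step 8 is the side branch to 15).

**Steps most likely to fail**

Step 11. What may go wrong: the potassium enolate may lose the C8 benzyloxy group by β-elimination before it is alkylated, or the strongly ionising medium may erode chair control and so the C8 configuration or the C1=C10 geometry. Fallback, setting out from 18 and coming back to the route at 22: the rearrangement is run with no enolate present. Carbinol 18 is silylated at the tertiary hydroxyl with N-(trimethylsilyl)imidazole in CH2Cl2 at rt to give the trimethylsilyl ether of 18 F1. Compound F1 is heated in base-washed glass in PhMe at about 170 °C in a sealed tube, so that the neutral siloxy-Cope rearrangement gives the ten-membered 6-(trimethylsilyloxy) triene F2. The enolate is then released from F2 only at −78 °C with MeLi in THF as the lithium dienolate F3, and F3 is alkylated with 19 in the presence of N,N'-dimethylpropyleneurea, which gives 22.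

Step 15. What may go wrong: the activated C8 oxyphosphonium may eliminate toward the allylic C9 hydrogens (a conjugated diene with C1=C10) instead of being displaced by the weakly acidic isobutyric acid, and free phosphine may add to the methylene lactone. Fallback, setting out from 30 and coming back to the route at 32: inversion by oxidation and reduction, then plain acylation. Alcohol 30 is oxidised with Dess–Martin periodinane and NaHCO3 in CH2Cl2 to the 8-oxo lactone F4. Luche reduction of F4 (NaBH4, CeCl3·7H2O, MeOH, −78 °C) should deliver hydride to the α face, anti to the β-oriented C7–C11 bond, and give the 8β-hydroxy lactone F5. Acylation of F5 with isobutyryl chloride, pyridine and 4-dimethylaminopyridine in CH2Cl2 gives 32.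

Step 12. What may go wrong: facial selectivity may be poor if the zinc chelate cannot form within the ring, so that hydride adds from the periphery to give the 6β-alcohol, which would close to the cis-fused lactone.

**Further compounds**
F1 | step 11 | trimethylsilyl ether of 18 (tertiary O–SiMe3) | CC(C)(C)[Si](C)(C)O[C@H]1C[C@@H](C(C)=C)[C@](O[Si](C)(C)C)(/C=C/OCc2ccc(OC)cc2)C=C1CO[Si](C)(C)C(C)(C)C
F2 | step 11 | ten-membered 6-(trimethylsilyloxy) triene (1(10)E,4Z,6Z; 3β,15-bis(TBS-oxy); 8α-(PMB-oxy)) | C1/C(C)=C/C[C@H](O[Si](C)(C)C(C)(C)C)/C(CO[Si](C)(C)C(C)(C)C)=C\C(\O[Si](C)(C)C)=C\[C@H]1OCc2ccc(OC)cc2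
F3 | step 11 | lithium dienolate corresponding to 21 | [Li+].C1/C(C)=C/C[C@H](O[Si](C)(C)C(C)(C)C)/C(CO[Si](C)(C)C(C)(C)C)=C\C(\[O-])=C\[C@H]1OCc2ccc(OC)cc2
F4 | step 15 | (1(10)E,4Z)-3β,15-bis(TBS-oxy)-8-oxogermacra-1(10),4,11(13)-trien-12,6α-olide | C=C1C(=O)O[C@@H]2/C=C(/CO[Si](C)(C)C(C)(C)C)[C@@H](O[Si](C)(C)C(C)(C)C)C/C=C(C)/CC(=O)[C@@H]12
F5 | step 15 | (1(10)E,4Z)-3β,15-bis(TBS-oxy)-8β-hydroxygermacra-1(10),4,11(13)-trien-12,6α-olide | C=C1C(=O)O[C@@H]2/C=C(/CO[Si](C)(C)C(C)(C)C)[C@@H](O[Si](C)(C)C(C)(C)C)C/C=C(C)/C[C@@H](O)[C@@H]12
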